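**Retrosynthetic overview**
1. Target ⇐ removal of two allyl-based protecting groups from a 3‑O‑angelate ⇐ 3‑ol ⇐ 3‑keto‑18‑ol, which is a masked ring‑A isoxazoline.
2. Key disconnection: ring A (C3–C4 bond, quaternary C4, C3=O and C18–O together) by an intramolecular nitrile oxide–alkene [3+2] cycloaddition onto a C5 isopropenyl group.
3. C8=CH2 by Wittig methylenation; C13=C14 by Horner–Wadsworth–Emmons olefination; C11–C13 by Michael addition of the C8–C9 enol silane to methyl vinyl ketone; C3 by hydroformylation of a C10 vinyl group.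
4. Ring B with C5 and C10 is carved out of (1S,5S)-verbenone: cuprate vinylation sets C10, cyclobutane opening turns the gem‑dimethyl bridge into the C5 isopropenyl group.
5. Ring order: ring B first (bought six‑membered ring of verbenone, pinane opened), ring A second (cycloaddition).

Assumption: positions are given in labdane numbering (C1–C20), and compounds 1, 2, 4, 13 and 19 are bought.

**Step 1**
Reactants: 1 (1S,5S)-(−)-verbenone; 2 vinylmagnesium bromide
Product: 3 trimethyl{[(1S,4R,5R)-4-ethenyl-4,6,6-trimethylbicyclo[3.1.1]hept-2-en-2-yl]oxy}silane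
Conditions: CuBr·SMe2 (10 mol%), TMSCl, THF, −78 → −30 °C; Et3N, pentane work-up
Reagents that add atoms: chlorotrimethylsilane, C[Si](C)(C)Cl
Why: Copper-catalysed, TMSCl-accelerated conjugate addition of the vinyl Grignard reagent to the β,β-disubstituted enone can only occur on the face opposite the gem-dimethyl bridge, so the new quaternary carbon (future C10) is set by the bought bridgehead (future C5), and the enolate is trapped regiospecifically as its silyl enol ether.

**Step 2**
Reactants: 3 silyl enol ether; 4 methyl vinyl ketone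
Product: 5 (1S,3R,4R,5R)-4-ethenyl-4,6,6-trimethyl-3-(3-oxobutyl)bicyclo[3.1.1]heptan-2-one
Conditions: Sc(OTf)3 (5 mol%), CH2Cl2, −78 → −40 °C; 1 M HCl work-up
Reagents that add atoms: none
Why: Mukaiyama–Michael addition of the only enol silane this ketone can form (the other α-carbon is a bridgehead) puts the C11–C13/C16 chain on C9; it enters anti to the gem-dimethyl bridge, which gives the 9-epi configuration that is corrected in step 7.

**Step 3**
Reactants: 5 bicyclic diketone
Product: 8 (2R,3R,4R)-3-ethenyl-3-methyl-2-(3-oxobutyl)-4-(prop-1-en-2-yl)cyclohexan-1-one, via tertiary iodide silyl enol ether 6 (not isolated), via isopropenyl silyl enol ether 7 (not isolated)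
Conditions: TMSCl, NaI, MeCN, −20 °C; DBU, 0 °C → rt; 1 M HCl–THF work-up
Reagents that add atoms: none
Why: Iodotrimethylsilane silylates the strained cyclobutyl ketone and iodide opens the cyclobutane bond next to it at the tertiary carbon (strain-driven homo-conjugate ring opening), DBU eliminates HI toward a methyl group (E2; the ring hydrogen at C5 is shielded by the neighbouring quaternary carbon) to unveil the isopropenyl group, and hydrolysis of the enol ether returns the C8 ketone with C5 and C10 untouched.

**Step 4**
Reactants: 8 ring-B diketone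
Product: 10 aldoxime of (2R,3R,4R)-3-methyl-2-(3-oxobutyl)-3-(3-oxopropyl)-4-(prop-1-en-2-yl)cyclohexan-1-one, via aldehyde 9 (not isolated)
Conditions: Rh(acac)(CO)2 (1 mol%), Xantphos (2 mol%), CO/H2 (1:1, 10 bar), toluene, 60 °C; then NH2OH·HCl (1.05 equiv), NaOAc, EtOH, 0 °C
Reagents that add atoms: carbon monoxide, [C-]#[O+]; hydroxylamine hydrochloride, NO.Cl
Why: Rhodium-catalysed hydroformylation adds the formyl carbon (C3) to the terminus of the monosubstituted vinyl group, which reacts faster than the hindered 1,1-disubstituted isopropenyl group and can only give the linear aldehyde because its inner carbon is neopentylic, and the aldehyde then forms its oxime much faster than either ketone.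

**Step 5**
Reactants: 10 aldoxime
Product: 12 9-epi tricyclic isoxazoline diketone (ring A closed; C3=N–O–C18 isoxazoline fused at C3–C4 of the trans-decalin; C8 ketone; 3-oxobutyl on C9), via nitrile oxide 11 (not isolated)
Conditions: PhI(OAc)2, TFA (cat.), MeOH, 0.01 M, 0 °C → rt
Reagents that add atoms: none
Why: Oxidation of the aldoxime gives the nitrile oxide, which closes ring A by intramolecular nitrile oxide–alkene 1,3-dipolar cycloaddition onto the isopropenyl group through a trans-fused chair; the isoxazoline CH2–O must lie close to the plane of C3=N and so becomes the equatorial C4 substituent, forcing the C4 methyl axial (cis to the C10 methyl), which is the required configuration of the quaternary C4.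

**Step 6**
Reactants: 12 isoxazoline diketone; 13 allyl diethylphosphonoacetate
Product: 14 9-epi allyl (2E)-enoate (side chain CH2CH2C(CH3)=CHCO2allyl on C9; C8 ketone and ring-A isoxazoline kept)
Conditions: NaH, THF, 0 → 45 °C
Reagents that add atoms: none
Why: Horner–Wadsworth–Emmons olefination takes place only at the unhindered methyl ketone (the ring ketone sits between a tertiary and a neopentylic centre) and gives mainly the E-trisubstituted enoate (about 6:1; the Z isomer is removed by chromatography).

**Step 7**
Reactants: 14 9-epi keto enoate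
Product: 15 8(17)-methylene isoxazoline allyl ester with the 9R configuration of the target
Conditions: Ph3PCH3Br, KOt-Bu (slight excess), THF–toluene, rt → 60 °C
Reagents that add atoms: methyltriphenylphosphonium bromide, [Br-].C[P+](c1ccccc1)(c1ccccc1)c1ccccc1
Why: Wittig methylenation of the C8 ketone; under the basic conditions C9 equilibrates through the enolate, and only the epimer with the equatorial side chain (H9 axial, on the face away from the axial C10 methyl) has a carbonyl face open to the ylide, so olefination drains the equilibrium toward the natural C9 configuration.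

**Step 8**
Reactants: 15 methylene isoxazoline
Product: 16 3-oxo-18-hydroxy allyl ester (β-hydroxy ketone; C4 bears axial CH3 and equatorial CH2OH)
Conditions: SmI2 (2.5 equiv), B(OH)3, THF–H2O, 0 °C
Reagents that add atoms: water, O
Why: Two-electron reductive cleavage of the isoxazoline N–O bond by SmI2 and hydrolysis of the resulting β-hydroxy imine unmask the C3 ketone and the C18 alcohol under buffered conditions that avoid retro-aldol loss of formaldehyde and leave C4 untouched.

**Step 9**
Reactants: 16 β-hydroxy ketone
Product: 17 18-O-allyloxycarbonyl 3-ketone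
Conditions: allyl chloroformate, pyridine, DMAP (cat.), CH2Cl2, 0 °C
Reagents that add atoms: allyl chloroformate, C=CCOC(Cl)=O
Why: Carbonate formation at the only hydroxyl group blocks the primary alcohol for the later esterification and removes the free aldol OH before the hydride step.

**Step 10**
Reactants: 17 keto carbonate
Product: 18 (3R)-3-hydroxy 18-O-allyloxycarbonyl allyl ester
Conditions: NaBH4, CeCl3·7H2O, MeOH, −40 °C; AcOH quench
Reagents that add atoms: none
Why: Luche reduction of the 4,4-disubstituted 3-ketone: hydride attacks axially, on the face opposite the axial C4 and C10 methyl groups, giving the equatorial 3-alcohol (3R) as in related 4,4-disubstituted 3-oxo terpenoids, without 1,4-reduction of the enoate.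

**Step 11**
Reactants: 18 secondary alcohol; 19 angelic acid
Product: 21 3-O-angeloyl 18-O-allyloxycarbonyl allyl ester, via mixed angelic 2,4,6-trichlorobenzoic anhydride 20 (not isolated)
Conditions: 2,4,6-trichlorobenzoyl chloride, Et3N, toluene, rt; then 18, 75 °C
Reagents that add atoms: none
Why: Yamaguchi-type esterification through the mixed anhydride acylates the hindered secondary alcohol at the angeloyl carbonyl without a nucleophilic catalyst, which keeps the Z (angelate) double bond from isomerising to the tiglate.

**Step 12**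
Reactants: 21 fully protected angelate
Product: 22 target acid
Conditions: Pd(PPh3)4 (5 mol%), morpholine, THF, rt; dilute citric acid work-up
Reagents that add atoms: none
Why: Palladium-catalysed allyl transfer to morpholine (Tsuji–Trost deallylation) cleaves the allyl ester and the allyl carbonate (with loss of CO2) under near-neutral conditions that leave the angelate, both alkenes and all stereocentres untouched.

**Compound list**
1 | (1S,5S)-(−)-verbenone, (1S,5S)-4,6,6-trimethylbicyclo[3.1.1]hept-3-en-2-one | CC1=CC(=O)[C@H]2C[C@@H]1C2(C)C | starting material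
2 | vinylmagnesium bromide (THF solution) | C=C[Mg]Br | starting material
3 | trimethyl{[(1S,4R,5R)-4-ethenyl-4,6,6-trimethylbicyclo[3.1.1]hept-2-en-2-yl]oxy}silane (vinyl anti to the gem-dimethyl bridge) | C[C@]1(C=C)C=C(O[Si](C)(C)C)[C@H]2C[C@@H]1C2(C)C | intermediate
4 | methyl vinyl ketone (but-3-en-2-one) | C=CC(C)=O | starting material
5 | (1S,3R,4R,5R)-4-ethenyl-4,6,6-trimethyl-3-(3-oxobutyl)bicyclo[3.1.1]heptan-2-one (vinyl and oxobutyl both anti to the gem-dimethyl bridge) | C[C@]1(C=C)[C@@H](CCC(C)=O)C(=O)[C@H]2C[C@@H]1C2(C)C | intermediate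
6 | ring-opened tertiary iodide (2-iodopropan-2-yl on C5) with the C8 ketone as its trimethylsilyl enol ether toward C7; configuration as in 8 | C[Si](C)(C)OC1=CC[C@H](C(C)(C)I)[C@@](C)(C=C)[C@H]1CCC(C)=O | intermediate
7 | isopropenyl compound with the C8 ketone still as its trimethylsilyl enol ether toward C7; configuration as in 8 | C[Si](C)(C)OC1=CC[C@H](C(C)=C)[C@@](C)(C=C)[C@H]1CCC(C)=O | intermediate
8 | (2R,3R,4R)-3-ethenyl-3-methyl-2-(3-oxobutyl)-4-(prop-1-en-2-yl)cyclohexan-1-one (ring B; C5 and C10 arranged as in the target, vinyl trans to isopropenyl; C9 epimeric) | O=C1CC[C@H](C(C)=C)[C@@](C)(C=C)[C@H]1CCC(C)=O | intermediate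
9 | (2R,3R,4R)-3-methyl-2-(3-oxobutyl)-3-(3-oxopropyl)-4-(prop-1-en-2-yl)cyclohexan-1-one | O=C1CC[C@H](C(C)=C)[C@@](C)(CCC=O)[C@H]1CCC(C)=O | intermediate
10 | aldoxime of 9 (E/Z mixture at C=N) | O=C1CC[C@H](C(C)=C)[C@@](C)(CCC=NO)[C@H]1CCC(C)=O | intermediate
11 | nitrile oxide from 10 | O=C1CC[C@H](C(C)=C)[C@@](C)(CCC#[N+][O-])[C@H]1CCC(C)=O | intermediate
12 | 9-epi tricyclic isoxazoline diketone: trans-decalin with C10 methyl, ring-A isoxazoline (C3=N–O–C18H2–C4, C4 methyl cis to C10 methyl), C8 ketone, 3-oxobutyl on C9 | O=C1CC[C@H]2[C@@](C)(CCC3=NOC[C@]23C)[C@H]1CCC(C)=O | intermediate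
13 | allyl diethylphosphonoacetate | C=CCOC(=O)CP(=O)(OCC)OCC | starting material
14 | 9-epi allyl (2E)-3-methyl-5-(8-oxo ring-A-isoxazoline decalin-9-yl)pent-2-enoate | O=C1CC[C@H]2[C@@](C)(CCC3=NOC[C@]23C)[C@H]1CC/C(C)=C/C(=O)OCC=C | intermediate
15 | allyl (2E)-enoate of the 8(17)-methylene ring-A isoxazoline; C4, C5, C9, C10 as in the target | C=C1CC[C@H]2[C@@](C)(CCC3=NOC[C@]23C)[C@@H]1CC/C(C)=C/C(=O)OCC=C | intermediate
16 | allyl 18-hydroxy-3-oxolabda-8(17),13E-dien-15-oate of the target series (CH2OH on C4 trans to the C10 methyl) | C=C1CC[C@H]2[C@@](C)(CCC(=O)[C@]2(C)CO)[C@@H]1CC/C(C)=C/C(=O)OCC=C | intermediate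
17 | 18-O-allyloxycarbonyl derivative of 16 | C=C1CC[C@H]2[C@@](C)(CCC(=O)[C@]2(C)COC(=O)OCC=C)[C@@H]1CC/C(C)=C/C(=O)OCC=C | intermediate
18 | (3R)-3-hydroxy compound from 17 (3-OH equatorial, trans to the C4 carbonate-bearing CH2) | C=C1CC[C@H]2[C@@](C)(CC[C@@H](O)[C@]2(C)COC(=O)OCC=C)[C@@H]1CC/C(C)=C/C(=O)OCC=C | intermediate
19 | angelic acid, (2Z)-2-methylbut-2-enoic acid | C/C=C(/C)C(=O)O | starting material
20 | angelic 2,4,6-trichlorobenzoic anhydride | C/C=C(/C)C(=O)OC(=O)c1c(Cl)cc(Cl)cc1Cl | intermediate
21 | 3-O-angeloyl 18-O-allyloxycarbonyl allyl ester | C=C1CC[C@H]2[C@@](C)(CC[C@@H](OC(=O)/C(C)=C\C)[C@]2(C)COC(=O)OCC=C)[C@@H]1CC/C(C)=C/C(=O)OCC=C | intermediate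
22 | (2E)-5-[(1R,4aS,5S,6R,8aS)-5-(hydroxymethyl)-5,8a-dimethyl-6-{[(2Z)-2-methylbut-2-enoyl]oxy}-2-methylidenedecahydronaphthalen-1-yl]-3-methylpent-2-enoic acid (3R,4S,5S,9R,10S in labdane numbering) | C=C1CC[C@H]2[C@@](C)(CC[C@@H](OC(=O)/C(C)=C\C)[C@]2(C)CO)[C@@H]1CC/C(C)=C/C(=O)O | target

**Total step count:** 12. **Longest linear sequence:** 12 steps (from 1).

**Steps most likely to fail, with fallbacks**

Step 3 (cyclobutane opening). The tertiary iodide may eliminate partly toward the ring (isopropylidene, which would destroy C5), and the 1,5-diketone may undergo aldol closure under DBU. The fallback sets out from 5 and comes back at 8. Instead of iodide capture and base-induced elimination, the ring is opened by a non-basic acetylative cleavage (BF3·OEt2, Zn(OAc)2, Ac2O, 0 °C). The tertiary cation loses a methyl proton in the acylating medium and the ring enol is trapped as its acetate, giving the isopropenyl ring-B enol acetate F1. Brief methanolysis (K2CO3, MeOH, 0 °C) then releases 8.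

Step 4 (hydroformylation beside the isopropenyl group). Selectivity between the neopentylic vinyl group and the isopropenyl group may be too low. The fallback sets out from 1 and comes back at 9. All three ring-A carbons are brought in as an allyl group whose terminus is oxidised, instead of adding CO. Allylcopper (allylMgBr, CuBr·SMe2, TMSCl, THF, −78 °C) adds to 1 to give the allyl enol silane F2. Mukaiyama–Michael addition to 4 gives the allyl bicyclic diketone F3. The ring opening of step 3 then proceeds through the allyl tertiary iodide silyl enol ether F4 and the allyl isopropenyl silyl enol ether F5 to the allyl ring-B diketone F6. An aldehyde-selective (anti-Markovnikov) Wacker oxidation (PdCl2(PhCN)2, CuCl2·2H2O, AgNO2, t-BuOH–MeNO2, O2), to which 1,1-disubstituted alkenes are inert, converts the allyl terminus into aldehyde 9, which is oximated to 10 as in step 4.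

Step 7 (C9 configuration during methylenation). The equilibrium at C9 is only modestly biased, so the 9-epimer may be carried into the alkene, and the base may also touch the enoate. The fallback sets out from 14 and comes back at 15. C9 is set by kinetic protonation instead of equilibration. Ketone 14 is converted under thermodynamic conditions (Me3SiI, (Me3Si)2NH, CH2Cl2) into the more substituted C8–C9 silyl enol ether F7. Buffered fluoride (TBAF, AcOH, THF, −78 °C) protonates the enolate axially on the face away from the C10 methyl, giving the 9S keto enoate F8. A base-free Wittig reaction (salt-free Ph3P=CH2 from Ph3PCH3Br and NaN(SiMe3)2, THF, 0 °C) then gives 15 before C9 can equilibrate.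

**Further compounds**
F1 | step 3 | 5-ethenyl-5-methyl-6-(3-oxobutyl)-4-(prop-1-en-2-yl)cyclohex-1-en-1-yl acetate, configuration as in 8 | CC(=O)OC1=CC[C@H](C(C)=C)[C@@](C)(C=C)[C@H]1CCC(C)=O
F2 | step 4 | trimethyl{[4,6,6-trimethyl-4-(prop-2-en-1-yl)bicyclo[3.1.1]hept-2-en-2-yl]oxy}silane, allyl anti to the gem-dimethyl bridge | C[C@]1(CC=C)C=C(O[Si](C)(C)C)[C@H]2C[C@@H]1C2(C)C
F3 | step 4 | 4,6,6-trimethyl-3-(3-oxobutyl)-4-(prop-2-en-1-yl)bicyclo[3.1.1]heptan-2-one, allyl and oxobutyl anti to the gem-dimethyl bridge | C[C@]1(CC=C)[C@@H](CCC(C)=O)C(=O)[C@H]2C[C@@H]1C2(C)C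
F4 | step 4 | allyl analogue of 6 (tertiary iodide, trimethylsilyl enol ether) | C[Si](C)(C)OC1=CC[C@H](C(C)(C)I)[C@@](C)(CC=C)[C@H]1CCC(C)=O
F5 | step 4 | allyl analogue of 7 (isopropenyl, trimethylsilyl enol ether) | C[Si](C)(C)OC1=CC[C@H](C(C)=C)[C@@](C)(CC=C)[C@H]1CCC(C)=O
F6 | step 4 | 3-methyl-2-(3-oxobutyl)-4-(prop-1-en-2-yl)-3-(prop-2-en-1-yl)cyclohexan-1-one, configuration as in 8 | O=C1CC[C@H](C(C)=C)[C@@](C)(CC=C)[C@H]1CCC(C)=O
F7 | step 7 | C8–C9 trimethylsilyl enol ether of 14 | C[Si](C)(C)OC1=C(CC/C(C)=C/C(=O)OCC=C)[C@]2(C)CCC3=NOC[C@]3(C)[C@H]2CC1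
F8 | step 7 | 9S epimer of 14 (side chain equatorial) | O=C1CC[C@H]2[C@@](C)(CCC3=NOC[C@]23C)[C@@H]1CC/C(C)=C/C(=O)OCC=C
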